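Ring B is built from acyclic carbon on an alkyl aryl ether of ring A, not by aryl–oxygen coupling. In ring B the C4' and C6' oxygens are meta, like the carbonyls of a cyclohexane-1,3-dione, and the ether carbon C1' lies alpha to C6' with the hydroxymethyl carbon C2' beside it. One operation, malonate conjugate addition to an α-aryloxy enone followed by Claisen closure of the methyl ketone, forms C2'–C3' and C4'–C5' and the complete carbocycle. The precursor is a 3-aryloxypent-3-en-2-one with a silyloxymethyl terminus, whose aryl group is benzyl-protected ring A. Decarboxylation, dehydrogenation and methylation aromatize ring B; a late Claisen rearrangement installs the prenyl group at C5.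

Key step: step 4

Labels: ring A carbons are C1–C6 (C1 carries CO2Me, C2 the ether oxygen to ring B, C4 the methyl group, C6 the second oxygen). Ring B carbons are C1'–C6' (C1' carries the ether oxygen, C2' the CH2O group, C4' and C6' the methoxy oxygens). Names keep these labels. TBS = tert-butyldimethylsilyl.

Assumption: the target has no stereocentre, so 4, 8–12 and 20 are carried as racemates or diastereomer mixtures; the SMILES of 9–11 show the relative configuration of one enantiomer.

Step 1
Reactants: 1 methyl 2,6-dihydroxy-4-methylbenzoate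
Product: 2 methyl 6-(benzyloxy)-2-hydroxy-4-methylbenzoate
Conditions: BnBr (1 equiv), K2CO3, acetone, 56 °C
Reagents that add atoms: benzyl bromide, BrCc1ccccc1
Why: Williamson etherification with one equivalent of benzyl bromide desymmetrises the two equivalent phenols statistically, the second alkylation being slowed because the remaining hydroxyl is hydrogen-bonded to the ester carbonyl, so the monoether should be separable from recovered 1 and the diether.

Step 2
Reactants: 2 methyl 6-(benzyloxy)-2-hydroxy-4-methylbenzoate; 3 dimethyl (1-diazo-2-oxopropyl)phosphonate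
Product: 4 dimethyl {1-[3-(benzyloxy)-2-(methoxycarbonyl)-5-methylphenoxy]-2-oxopropyl}phosphonate (racemic)
Conditions: Rh2(OAc)4 (cat.), ClCH2CH2Cl, 80 °C, slow addition of 3
Reagents that add atoms: none
Why: The rhodium carbenoid formed from the diazo ketophosphonate inserts into the phenolic O–H bond (carbenoid O–H insertion), which makes the ring A–O–C1' bond without aryl–oxygen coupling; the new CH(O)(P) centre forms racemic and is erased in step 3.

Step 3
Reactants: 4 dimethyl {1-[3-(benzyloxy)-2-(methoxycarbonyl)-5-methylphenoxy]-2-oxopropyl}phosphonate; 5 (tert-butyldimethylsilyloxy)acetaldehyde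
Product: 6 methyl 6-(benzyloxy)-2-{[(2Z)-1-(tert-butyldimethylsilyloxy)-4-oxopent-2-en-3-yl]oxy}-4-methylbenzoate
Conditions: LiCl, DBU, MeCN, 0 °C to rt
Reagents that add atoms: none
Why: Horner–Wadsworth–Emmons olefination under Masamune–Roush conditions is mild enough for the enolisable silyloxyacetaldehyde and should favour the isomer with acetyl trans to CH2OTBS, although either alkene isomer can be used because C2' becomes sp3 in step 4.

Step 4
Reactants: 6 methyl 6-(benzyloxy)-2-{[(2Z)-1-(tert-butyldimethylsilyloxy)-4-oxopent-2-en-3-yl]oxy}-4-methylbenzoate; 7 dimethyl malonate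
Product: 9 methyl 3-[3-(benzyloxy)-2-(methoxycarbonyl)-5-methylphenoxy]-2-[(tert-butyldimethylsilyloxy)methyl]-4,6-dioxocyclohexane-1-carboxylate (racemic all-trans isomer), via Michael adduct 8 (not isolated)
Conditions: NaOMe (2.2 equiv), MeOH, 0 °C to 65 °C; then AcOH
Reagents that add atoms: none
Why: Methoxide generates the malonate anion, which adds in conjugate fashion to C2', the only electrophilic alkene carbon of the α-aryloxy enone (C2'–C3' bond), and after proton transfer the enolate on the methyl side of the ketone (C5') attacks a malonate ester carbonyl (C4'–C5' bond) with loss of methoxide. The closest known reaction type is the Michael–Claisen (Dieckmann-type) annulation of malonates with methyl enones that gives 4-alkoxycarbonylcyclohexane-1,3-diones, as in the dimedone synthesis. The one new ring closes in the 6-exo-trig mode. The three new stereocentres C1', C2' and C3' are set under thermodynamic control, since C1' and C3' are alpha to carbonyl groups and epimerise in methoxide to the all-equatorial all-trans racemate; all three are removed again on aromatization. The step needs regioselectivity and chemoselectivity, and the substrate secures both: only addition at C2' and closure from the methyl group can give a six-membered ring (the C1' enolate would give a four-membered one), the ring A ester is flanked by two ortho oxygen substituents and is a poor acceptor, aryloxide cannot be lost by β-elimination because C2', the only sp3 carbon next to C1', is not acidic, and deprotonation of the acidic 1,3-dione product drives the equilibria forward.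

Step 5
Reactants: 9 methyl 3-[3-(benzyloxy)-2-(methoxycarbonyl)-5-methylphenoxy]-2-[(tert-butyldimethylsilyloxy)methyl]-4,6-dioxocyclohexane-1-carboxylate
Product: 10 methyl 6-(benzyloxy)-2-({2-[(tert-butyldimethylsilyloxy)methyl]-4,6-dioxocyclohexyl}oxy)-4-methylbenzoate (racemic trans isomer)
Conditions: LiCl, H2O, DMSO, 130 °C
Reagents that add atoms: none
Why: Krapcho demethoxycarbonylation removes only the ester that has a β-carbonyl to stabilise the carbanion left on loss of CO2, while the di-ortho-substituted benzoate of ring A should be inert; C3' becomes CH2 and the trans relation of C1' and C2' is kept or restored by enolisation.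

Step 6
Reactants: 10 methyl 6-(benzyloxy)-2-({2-[(tert-butyldimethylsilyloxy)methyl]-4,6-dioxocyclohexyl}oxy)-4-methylbenzoate
Product: 11 methyl 6-(benzyloxy)-2-({6-[(tert-butyldimethylsilyloxy)methyl]-4-methoxy-2-oxocyclohex-3-en-1-yl}oxy)-4-methylbenzoate (racemic trans isomer)
Conditions: Me3SiCHN2, MeOH/PhMe, 0 °C to rt
Reagents that add atoms: (trimethylsilyl)diazomethane, C[Si](C)(C)C=[N+]=[N-]
Why: The acidic enol of the 1,3-dione is O-methylated by diazomethane released from Me3SiCHN2 and methanol, without base or acid, so C-methylation at C5' and silyl ether loss are avoided; the less hindered C4' oxygen should react preferentially and any O6' regioisomer would be removed by chromatography.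

Step 7
Reactants: 11 methyl 6-(benzyloxy)-2-({6-[(tert-butyldimethylsilyloxy)methyl]-4-methoxy-2-oxocyclohex-3-en-1-yl}oxy)-4-methylbenzoate
Product: 14 methyl 6-(benzyloxy)-2-{2-[(tert-butyldimethylsilyloxy)methyl]-6-hydroxy-4-methoxyphenoxy}-4-methylbenzoate, via silyl dienol ether 12 (not isolated), via cyclohexadienone 13 (not isolated)
Conditions: LiN(iPr)2, Me3SiCl (in situ quench), THF, −78 °C; then Pd(OAc)2 (1.1 equiv), MeCN, rt
Reagents that add atoms: none
Why: Saegusa–Ito oxidation, in which kinetic deprotonation at C1' with immediate silylation gives the 2-silyloxydiene, whose palladium enolate undergoes β-hydride elimination toward C2' to give a cross-conjugated dienone with CH2 at C3' that tautomerises irreversibly to the phenol, erasing both sp3 stereocentres.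

Step 8
Reactants: 14 methyl 6-(benzyloxy)-2-{2-[(tert-butyldimethylsilyloxy)methyl]-6-hydroxy-4-methoxyphenoxy}-4-methylbenzoate
Product: 15 methyl 6-(benzyloxy)-2-{2-[(tert-butyldimethylsilyloxy)methyl]-4,6-dimethoxyphenoxy}-4-methylbenzoate
Conditions: MeI, K2CO3, acetone, 50 °C
Reagents that add atoms: iodomethane, CI
Why: Williamson O-methylation of the only free phenol completes the 4',6'-dimethoxy pattern of ring B, and excess iodomethane should trap the phenoxide faster than it can lactonise onto the hindered ring A ester.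

Step 9
Reactants: 15 methyl 6-(benzyloxy)-2-{2-[(tert-butyldimethylsilyloxy)methyl]-4,6-dimethoxyphenoxy}-4-methylbenzoate
Product: 16 methyl 2-{2-[(tert-butyldimethylsilyloxy)methyl]-4,6-dimethoxyphenoxy}-6-hydroxy-4-methylbenzoate
Conditions: H2 (1 atm), Pd/C, EtOAc, rt
Reagents that add atoms: none
Why: Catalytic hydrogenolysis cleaves the aryl benzyl ether much faster than the benzylic C–O bond of the silyl ether in a neutral aprotic solvent, which frees the C6 phenol.

Step 10
Reactants: 16 methyl 2-{2-[(tert-butyldimethylsilyloxy)methyl]-4,6-dimethoxyphenoxy}-6-hydroxy-4-methylbenzoate; 17 3-chloro-3-methylbut-1-yne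
Product: 18 methyl 2-{2-[(tert-butyldimethylsilyloxy)methyl]-4,6-dimethoxyphenoxy}-4-methyl-6-[(2-methylbut-3-yn-2-yl)oxy]benzoate
Conditions: DBU, CuCl2 (cat.), MeCN, 0 °C to rt
Reagents that add atoms: none
Why: Copper-catalysed O-propargylation of phenols with tertiary propargylic chlorides proceeds through a copper acetylide that ionises readily, so the DBU-generated phenoxide forms the 1,1-dimethylpropargyl ether without a direct SN2 displacement at the tertiary carbon.

Step 11
Reactants: 18 methyl 2-{2-[(tert-butyldimethylsilyloxy)methyl]-4,6-dimethoxyphenoxy}-4-methyl-6-[(2-methylbut-3-yn-2-yl)oxy]benzoate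
Product: 19 methyl 2-{2-[(tert-butyldimethylsilyloxy)methyl]-4,6-dimethoxyphenoxy}-4-methyl-6-[(2-methylbut-3-en-2-yl)oxy]benzoate
Conditions: H2 (1 atm), Pd/CaCO3 poisoned with Pb(OAc)2, quinoline, EtOAc, rt
Reagents that add atoms: none
Why: Lindlar semihydrogenation stops at the terminal alkene on the lead-poisoned palladium surface and leaves the aryl ethers, the ester and the benzylic silyl ether untouched.

Step 12
Reactants: 19 methyl 2-{2-[(tert-butyldimethylsilyloxy)methyl]-4,6-dimethoxyphenoxy}-4-methyl-6-[(2-methylbut-3-en-2-yl)oxy]benzoate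
Product: 21 methyl 2-{2-[(tert-butyldimethylsilyloxy)methyl]-4,6-dimethoxyphenoxy}-6-hydroxy-4-methyl-5-(3-methylbut-2-en-1-yl)benzoate, via cyclohexadienone 20 (not isolated)
Conditions: PhNEt2, 120 °C
Reagents that add atoms: none
Why: Aromatic Claisen rearrangement moves the allyl unit with inversion to C5, the only ortho position that carries hydrogen (C1 holds the ester), so the 1,1-dimethylallyl ether becomes the prenyl group; the transient C5 stereocentre of the dienone disappears on tautomerisation to the phenol.

Step 13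
Reactants: 21 methyl 2-{2-[(tert-butyldimethylsilyloxy)methyl]-4,6-dimethoxyphenoxy}-6-hydroxy-4-methyl-5-(3-methylbut-2-en-1-yl)benzoate
Product: 22 methyl 6-hydroxy-2-[2-(hydroxymethyl)-4,6-dimethoxyphenoxy]-4-methyl-5-(3-methylbut-2-en-1-yl)benzoate (CNP0583011.0)
Conditions: Bu4NF, AcOH, THF, 0 °C to rt
Reagents that add atoms: none
Why: Fluoride-mediated desilylation is driven by Si–F bond formation, and the acetic acid buffer avoids both strongly basic phenoxide conditions and the acid-catalysed cyclisation of the ortho-prenylphenol to a chroman.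

Compound list
1 | methyl 2,6-dihydroxy-4-methylbenzoate | COC(=O)c1c(O)cc(C)cc1O | starting material
2 | methyl 6-(benzyloxy)-2-hydroxy-4-methylbenzoate | COC(=O)c1c(O)cc(C)cc1OCc1ccccc1 | intermediate
3 | dimethyl (1-diazo-2-oxopropyl)phosphonate | CC(=O)C(=[N+]=[N-])P(=O)(OC)OC | starting material
4 | dimethyl {1-[3-(benzyloxy)-2-(methoxycarbonyl)-5-methylphenoxy]-2-oxopropyl}phosphonate (racemic) | CC(=O)C(Oc1cc(C)cc(OCc2ccccc2)c1C(=O)OC)P(=O)(OC)OC | intermediate
5 | (tert-butyldimethylsilyloxy)acetaldehyde | O=CCO[Si](C)(C)C(C)(C)C | starting material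
6 | methyl 6-(benzyloxy)-2-{[(2Z)-1-(tert-butyldimethylsilyloxy)-4-oxopent-2-en-3-yl]oxy}-4-methylbenzoate | CC(=O)/C(Oc1cc(C)cc(OCc2ccccc2)c1C(=O)OC)=C/CO[Si](C)(C)C(C)(C)C | intermediate
7 | dimethyl malonate | COC(=O)CC(=O)OC | starting material
8 | dimethyl 2-{3-[3-(benzyloxy)-2-(methoxycarbonyl)-5-methylphenoxy]-1-(tert-butyldimethylsilyloxy)-4-oxopentan-2-yl}malonate (racemic diastereomer mixture) | CC(=O)C(Oc1cc(C)cc(OCc2ccccc2)c1C(=O)OC)C(CO[Si](C)(C)C(C)(C)C)C(C(=O)OC)C(=O)OC | intermediate (not isolated)
9 | methyl 3-[3-(benzyloxy)-2-(methoxycarbonyl)-5-methylphenoxy]-2-[(tert-butyldimethylsilyloxy)methyl]-4,6-dioxocyclohexane-1-carboxylate (racemic, 1,2-trans and 2,3-trans) | COC(=O)[C@@H]1C(=O)CC(=O)[C@H](Oc2cc(C)cc(OCc3ccccc3)c2C(=O)OC)[C@H]1CO[Si](C)(C)C(C)(C)C | intermediate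
10 | methyl 6-(benzyloxy)-2-({2-[(tert-butyldimethylsilyloxy)methyl]-4,6-dioxocyclohexyl}oxy)-4-methylbenzoate (racemic, C1'/C2' trans) | O=C1CC(=O)[C@H](Oc2cc(C)cc(OCc3ccccc3)c2C(=O)OC)[C@@H](CO[Si](C)(C)C(C)(C)C)C1 | intermediate
11 | methyl 6-(benzyloxy)-2-({6-[(tert-butyldimethylsilyloxy)methyl]-4-methoxy-2-oxocyclohex-3-en-1-yl}oxy)-4-methylbenzoate (racemic, C1'/C2' trans) | COC1=CC(=O)[C@H](Oc2cc(C)cc(OCc3ccccc3)c2C(=O)OC)[C@@H](CO[Si](C)(C)C(C)(C)C)C1 | intermediate
12 | methyl 6-(benzyloxy)-2-({6-[(tert-butyldimethylsilyloxy)methyl]-4-methoxy-2-(trimethylsilyloxy)cyclohexa-1,3-dien-1-yl}oxy)-4-methylbenzoate (racemic) | COC1=CC(O[Si](C)(C)C)=C(Oc2cc(C)cc(OCc3ccccc3)c2C(=O)OC)C(CO[Si](C)(C)C(C)(C)C)C1 | intermediate (not isolated)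
13 | methyl 6-(benzyloxy)-2-({2-[(tert-butyldimethylsilyloxy)methyl]-4-methoxy-6-oxocyclohexa-1,4-dien-1-yl}oxy)-4-methylbenzoate | COC1=CC(=O)C(Oc2cc(C)cc(OCc3ccccc3)c2C(=O)OC)=C(CO[Si](C)(C)C(C)(C)C)C1 | intermediate (not isolated)
14 | methyl 6-(benzyloxy)-2-{2-[(tert-butyldimethylsilyloxy)methyl]-6-hydroxy-4-methoxyphenoxy}-4-methylbenzoate | COC(=O)c1c(OCc2ccccc2)cc(C)cc1Oc1c(O)cc(OC)cc1CO[Si](C)(C)C(C)(C)C | intermediate
15 | methyl 6-(benzyloxy)-2-{2-[(tert-butyldimethylsilyloxy)methyl]-4,6-dimethoxyphenoxy}-4-methylbenzoate | COC(=O)c1c(OCc2ccccc2)cc(C)cc1Oc1c(OC)cc(OC)cc1CO[Si](C)(C)C(C)(C)C | intermediate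
16 | methyl 2-{2-[(tert-butyldimethylsilyloxy)methyl]-4,6-dimethoxyphenoxy}-6-hydroxy-4-methylbenzoate | COC(=O)c1c(O)cc(C)cc1Oc1c(OC)cc(OC)cc1CO[Si](C)(C)C(C)(C)C | intermediate
17 | 3-chloro-3-methylbut-1-yne | C#CC(C)(C)Cl | starting material
18 | methyl 2-{2-[(tert-butyldimethylsilyloxy)methyl]-4,6-dimethoxyphenoxy}-4-methyl-6-[(2-methylbut-3-yn-2-yl)oxy]benzoate | COC(=O)c1c(OC(C)(C)C#C)cc(C)cc1Oc1c(OC)cc(OC)cc1CO[Si](C)(C)C(C)(C)C | intermediate
19 | methyl 2-{2-[(tert-butyldimethylsilyloxy)methyl]-4,6-dimethoxyphenoxy}-4-methyl-6-[(2-methylbut-3-en-2-yl)oxy]benzoate | COC(=O)c1c(OC(C)(C)C=C)cc(C)cc1Oc1c(OC)cc(OC)cc1CO[Si](C)(C)C(C)(C)C | intermediate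
20 | methyl 2-{2-[(tert-butyldimethylsilyloxy)methyl]-4,6-dimethoxyphenoxy}-4-methyl-5-(3-methylbut-2-en-1-yl)-6-oxocyclohexa-1,3-diene-1-carboxylate (racemic) | COC(=O)C1=C(Oc2c(CO[Si](C)(C)C(C)(C)C)cc(OC)cc2OC)C=C(C)C(CC=C(C)C)C1=O | intermediate (not isolated)
21 | methyl 2-{2-[(tert-butyldimethylsilyloxy)methyl]-4,6-dimethoxyphenoxy}-6-hydroxy-4-methyl-5-(3-methylbut-2-en-1-yl)benzoate | COC(=O)c1c(Oc2c(CO[Si](C)(C)C(C)(C)C)cc(OC)cc2OC)cc(C)c(CC=C(C)C)c1O | intermediate
22 | methyl 6-hydroxy-2-[2-(hydroxymethyl)-4,6-dimethoxyphenoxy]-4-methyl-5-(3-methylbut-2-en-1-yl)benzoate (CNP0583011.0) | COC(=O)c1c(Oc2c(CO)cc(OC)cc2OC)cc(C)c(CC=C(C)C)c1O | target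

Total step count: 13. Longest linear sequence: 13 steps (1 to 22).

Steps most likely to fail

Step 4. Conjugate addition to the alkene, which is both β-substituted and deactivated by the oxygen on its α-carbon, may be slow. Base-mediated γ-deprotonation with alkene migration, methanolysis of the silyl ether, or acylation of the C1' enolate by the ring A ester could then overtake the annulation. The fallback sets out from 6 and replaces the basic malonate addition by a Lewis-acid-mediated Mukaiyama–Michael addition of an acetate equivalent. 1-(tert-Butyldimethylsilyloxy)-1-methoxyethene with TiCl4 in CH2Cl2 at −78 °C should add to C2' of the chelated enone to give methyl 4-[3-(benzyloxy)-2-(methoxycarbonyl)-5-methylphenoxy]-3-[(tert-butyldimethylsilyloxy)methyl]-5-oxohexanoate F1. Treatment of F1 with KOtBu in THF at 0 °C should close the same C4'–C5' bond by 6-exo-trig Claisen condensation of the methyl ketone enolate onto the ester. After mild acidic work-up this comes back to the route at dione 10, and step 5 is no longer needed.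

Step 7. Silylation and palladation at the fully substituted, aryloxy-bearing C1' may be slow, so that protodesilylation simply returns 11 or the oxidation stalls. The fallback sets out from 11 and replaces the palladium-mediated oxidation by selenoxide elimination. LiN(iPr)2 in THF at −78 °C followed by PhSeCl should give methyl 6-(benzyloxy)-2-({6-[(tert-butyldimethylsilyloxy)methyl]-4-methoxy-2-oxo-1-(phenylselanyl)cyclohex-3-en-1-yl}oxy)-4-methylbenzoate F2, with selenium entering trans to the CH2OTBS group and therefore cis to the C2' hydrogen. H2O2 and pyridine in CH2Cl2 at 0 °C should oxidise it to the selenoxide, methyl 6-(benzyloxy)-2-({6-[(tert-butyldimethylsilyloxy)methyl]-4-methoxy-2-oxo-1-(phenylseleninyl)cyclohex-3-en-1-yl}oxy)-4-methylbenzoate F3. Syn-elimination toward C2' then gives cyclohexadienone 13, which tautomerises, so the fallback comes back to the route at 14.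

Step 10. The phenoxide of 16 is hindered and hydrogen-bonded to the ester, so elimination of the tertiary chloride to the enyne may outrun ether formation. The fallback sets out from 16 and uses a palladium π-allyl electrophile instead of a propargylic one. tert-Butyl (2-methylbut-3-en-2-yl) carbonate with the zerovalent palladium complex Pd(PPh3)4 in THF at 0 °C should give branched-selective decarboxylative O-allylation (Tsuji–Trost etherification). This comes back to the route at the 1,1-dimethylallyl ether 19, so step 11 is skipped; this fallback makes no new compound (F0).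

Further compounds
F1 | step 4 | methyl 4-[3-(benzyloxy)-2-(methoxycarbonyl)-5-methylphenoxy]-3-[(tert-butyldimethylsilyloxy)methyl]-5-oxohexanoate (racemic diastereomer mixture) | CC(=O)C(Oc1cc(C)cc(OCc2ccccc2)c1C(=O)OC)C(CO[Si](C)(C)C(C)(C)C)CC(=O)OC
F2 | step 7 | methyl 6-(benzyloxy)-2-({6-[(tert-butyldimethylsilyloxy)methyl]-4-methoxy-2-oxo-1-(phenylselanyl)cyclohex-3-en-1-yl}oxy)-4-methylbenzoate (racemic, selenium trans to CH2OTBS) | COC1=CC(=O)[C@](Oc2cc(C)cc(OCc3ccccc3)c2C(=O)OC)([Se]c2ccccc2)[C@@H](CO[Si](C)(C)C(C)(C)C)C1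
F3 | step 7 | methyl 6-(benzyloxy)-2-({6-[(tert-butyldimethylsilyloxy)methyl]-4-methoxy-2-oxo-1-(phenylseleninyl)cyclohex-3-en-1-yl}oxy)-4-methylbenzoate (racemic, mixture at selenium) | COC1=CC(=O)[C@](Oc2cc(C)cc(OCc3ccccc3)c2C(=O)OC)([Se](=O)c2ccccc2)[C@@H](CO[Si](C)(C)C(C)(C)C)C1
F0 | step 10 | none | none
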